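**Retrosynthetic overview**

1. The butenolide is attached last: Heck coupling of a terminal (2E)-dienol with 4-bromofuran-2(5H)-one forms the C1'–C4 bond of the furanone.
2. The trisubstituted alkene and its CH2OH come from a one-pot aldol/mesylation/elimination of a saturated ethyl ester with acrolein, then reduction of the ester.
3. The ring-to-chain bond comes from a B-alkyl Suzuki coupling of a tetrasubstituted enol triflate with the 9-BBN adduct of ethyl but-3-enoate.
4. Ring B is made by one-carbon ring expansion of a cis-hydrindan-1-one with diazoethane (1,2-shift of the ring CH2 from the carbonyl carbon to the diazo carbon); this brings in the methyl-bearing carbon, and the single enolisable position then gives the enol triflate.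
5. Ring A and both stereocentres come from an enantioselective radical conjugate addition / enolate alkylation of 2-methylcyclopent-2-en-1-one with 5-bromo-2-methylpent-2-ene. Ring order: cyclopentenone (bought), ring A, five-membered ring expanded to ring B, butenolide (bought).

Assumption: the target is taken exactly as the SMILES gives it, a cis-fused (4aR,8aS) decalin with a (1E,3E) diene; the sense of induction of the amine catalyst in step 1 must be found by experiment, and the pseudo-enantiomer (quinine- or quinidine-derived) that gives (3S)-3 is the one used.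

Shorthand: Dec = (4aR,8aS)-2,5,5,8a-tetramethyl-3,4,4a,5,6,7,8,8a-octahydronaphthalen-1-yl (cis ring fusion, 8a-CH3 and 4a-H on the same face, ring double bond C1=C2).

**Route**

Step 1
Reactants: 1 2-methylcyclopent-2-en-1-one; 2 5-bromo-2-methylpent-2-ene
Product: 4 (3aR,7aS)-4,4,7a-trimethyloctahydro-1H-inden-1-one (cis-fused), via bromo ketone 3 (not isolated)
Conditions: Fe(acac)3 (30 mol %), PhSiH3, 9-amino-9-deoxy-epi-quinine·2 CF3CO2H (20 mol %), EtOH, 0 °C to rt; evaporate; t-BuOK, THF, 0 °C to rt
Reagents that add atoms: none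
Why: Proposed new method: iron-hydride hydrogen-atom transfer to 2 gives the tertiary radical, which adds to C-3 of the chiral iminium ion formed from 1 and the primary amine (the cationic iminium is far more reactive toward this nucleophilic radical than free 1, and the catalyst shields one face, so C-3 is set by the catalyst); reduction of the radical cation by divalent iron and hydrolysis give ketone 3, and t-BuOK then closes ring A by 6-exo-tet enolate alkylation, which is geometrically restricted to the cis ring fusion and so sets C-7a; the closest known chemistry is the racemic Fe(acac)3/PhSiH3 reductive olefin–enone coupling (Giese addition) and the trapping of alkyl radicals by chiral iminium ions of cyclic enones.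

Step 2
Reactants: 4 (3aR,7aS)-4,4,7a-trimethyloctahydro-1H-inden-1-one
Product: 5 (4aR,8aS)-2,5,5,8a-tetramethyloctahydronaphthalen-1(2H)-one (both C-2 epimers)
Conditions: MeCHN2 (pre-formed, Et2O solution), Sc(OTf)3 (10 mol %), CH2Cl2, −78 to −20 °C
Reagents that add atoms: diazoethane, CC=[N+]=[N-]
Why: Lewis-acid-catalysed diazoalkane–ketone homologation (Tiffeneau–Demjanov-type ring expansion): diazoethane adds to the activated C-1 carbonyl and the unhindered ring CH2 (C-2), not the quaternary C-7a, undergoes the 1,2-shift with loss of N2, so the CHMe unit ends up between the carbonyl and the old C-2; the two ring-fusion centres are untouched and the new C-2 centre is erased in step 3.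

Step 3
Reactants: 5 (4aR,8aS)-2,5,5,8a-tetramethyloctahydronaphthalen-1(2H)-one
Product: 7 Dec trifluoromethanesulfonate (Dec–OTf), via potassium enolate 6 (not isolated)
Conditions: KN(SiMe3)2, THF, −78 to 0 °C; PhNTf2, −78 °C to rt
Reagents that add atoms: N-phenylbis(trifluoromethanesulfonimide) (PhNTf2), O=S(=O)(N(c1ccccc1)S(=O)(=O)C(F)(F)F)C(F)(F)F
Why: Regiospecific enolate O-triflation: the ketone has an α-hydrogen only at C-2 (C-8a is quaternary), so both epimers give the same tetrasubstituted enolate, which is trapped on oxygen.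

Step 4
Reactants: 7 Dec trifluoromethanesulfonate; 8 ethyl but-3-enoate
Product: 10 ethyl 4-Dec-butanoate, via alkylborane 9 (not isolated)
Conditions: 8, 9-BBN, THF, 0 °C to rt; then 7, PdCl2(dppf) (10 mol %), AsPh3, K3PO4 (aq), DMF, 60 °C
Reagents that add atoms: none
Why: Anti-Markovnikov hydroboration of the terminal alkene followed by B-alkyl Suzuki–Miyaura coupling (oxidative addition of zerovalent palladium into the C–OTf bond, base-assisted transmetalation, reductive elimination) joins the chain to C-1 of the ring without moving the ring double bond.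

Step 5
Reactants: 10 ethyl 4-Dec-butanoate; 11 acrolein
Product: 15 ethyl (2E)-2-(2-Dec-ethyl)penta-2,4-dienoate, via lithium enolate 12 (not isolated), via lithium aldolate 13 (not isolated), via mesylate 14 (not isolated)
Conditions: LiN(i-Pr)2, THF, −78 °C; 11, −78 °C; MsCl, −78 to 0 °C; DBU, 0 °C to rt
Reagents that add atoms: none
Why: Aldol addition of the ester enolate to the aldehyde carbon of acrolein, O-mesylation of the aldolate and E1cB elimination; the (2E)-dienoate, with the ester trans to the vinyl group, is expected as the major isomer because it has the least allylic strain, and this places the future CH2OH cis to H-3 (any 2Z isomer is removed by chromatography).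

Step 6
Reactants: 15 ethyl (2E)-2-(2-Dec-ethyl)penta-2,4-dienoate
Product: 16 (2E)-2-(2-Dec-ethyl)penta-2,4-dien-1-ol
Conditions: i-Bu2AlH, CH2Cl2, −78 °C; aq. KNaC4H4O6
Reagents that add atoms: none
Why: 1,2-Reduction of the conjugated ester by the aluminium hydride gives the allylic alcohol and leaves the diene and its geometry intact.

Step 7
Reactants: 16 (2E)-2-(2-Dec-ethyl)penta-2,4-dien-1-ol; 17 4-bromofuran-2(5H)-one
Product: 18 4-[(1E,3E)-4-(hydroxymethyl)-6-Dec-hexa-1,3-dien-1-yl]furan-2(5H)-one (target)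
Conditions: Pd(OAc)2 (10 mol %), P(o-tol)3, NaHCO3, Bu4NCl, DMF, 60 °C
Reagents that add atoms: none
Why: Mizoroki–Heck reaction: zerovalent palladium inserts into the vinylogous acyl bromide, the furanonyl group adds to the unhindered terminal CH2 of the diene, and syn β-hydride elimination gives the (E)-alkene conjugated with the butenolide; the tri- and tetrasubstituted alkenes do not insert.

**Compound list**

1 | 2-methylcyclopent-2-en-1-one | CC1=CCCC1=O | starting material
2 | 5-bromo-2-methylpent-2-ene | CC(C)=CCCBr | starting material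
3 | (3S)-3-(5-bromo-2-methylpentan-2-yl)-2-methylcyclopentan-1-one (both C-2 epimers) | O=C1CC[C@H](C(C)(C)CCCBr)C1C | intermediate (not isolated)
4 | (3aR,7aS)-4,4,7a-trimethyloctahydro-1H-inden-1-one | O=C1CC[C@@H]2C(C)(C)CCC[C@]12C | intermediate
5 | (4aR,8aS)-2,5,5,8a-tetramethyloctahydronaphthalen-1(2H)-one (both C-2 epimers) | CC1C(=O)[C@@]2(C)CCCC(C)(C)[C@H]2CC1 | intermediate
6 | potassium (4aR,8aS)-2,5,5,8a-tetramethyl-3,4,4a,5,6,7,8,8a-octahydronaphthalen-1-olate | CC1=C([O-])[C@@]2(C)CCCC(C)(C)[C@H]2CC1.[K+] | intermediate (not isolated)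
7 | (4aR,8aS)-2,5,5,8a-tetramethyl-3,4,4a,5,6,7,8,8a-octahydronaphthalen-1-yl trifluoromethanesulfonate | CC1=C(OS(=O)(=O)C(F)(F)F)[C@@]2(C)CCCC(C)(C)[C@H]2CC1 | intermediate
8 | ethyl but-3-enoate | C=CCC(=O)OCC | starting material
9 | ethyl 4-(9-borabicyclo[3.3.1]nonan-9-yl)butanoate | CCOC(=O)CCCB1C2CCCC1CCC2 | intermediate (not isolated)
10 | ethyl 4-[(4aR,8aS)-2,5,5,8a-tetramethyl-3,4,4a,5,6,7,8,8a-octahydronaphthalen-1-yl]butanoate | CC1=C(CCCC(=O)OCC)[C@@]2(C)CCCC(C)(C)[C@H]2CC1 | intermediate
11 | acrolein (prop-2-enal) | C=CC=O | starting material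
12 | lithium enolate of 10 (lithium 1-ethoxy-4-Dec-but-1-en-1-olate) | CC1=C(CCC=C([O-])OCC)[C@@]2(C)CCCC(C)(C)[C@H]2CC1.[Li+] | intermediate (not isolated)
13 | lithium 4-(ethoxycarbonyl)-6-Dec-hex-1-en-3-olate (diastereomer mixture) | CC1=C(CCC(C([O-])C=C)C(=O)OCC)[C@@]2(C)CCCC(C)(C)[C@H]2CC1.[Li+] | intermediate (not isolated)
14 | ethyl 2-(2-Dec-ethyl)-3-[(methylsulfonyl)oxy]pent-4-enoate (diastereomer mixture) | CC1=C(CCC(C(OS(C)(=O)=O)C=C)C(=O)OCC)[C@@]2(C)CCCC(C)(C)[C@H]2CC1 | intermediate (not isolated)
15 | ethyl (2E)-2-{2-[(4aR,8aS)-2,5,5,8a-tetramethyl-3,4,4a,5,6,7,8,8a-octahydronaphthalen-1-yl]ethyl}penta-2,4-dienoate | CC1=C(CC/C(=C\C=C)C(=O)OCC)[C@@]2(C)CCCC(C)(C)[C@H]2CC1 | intermediate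
16 | (2E)-2-{2-[(4aR,8aS)-2,5,5,8a-tetramethyl-3,4,4a,5,6,7,8,8a-octahydronaphthalen-1-yl]ethyl}penta-2,4-dien-1-ol | CC1=C(CC/C(=C\C=C)CO)[C@@]2(C)CCCC(C)(C)[C@H]2CC1 | intermediate
17 | 4-bromofuran-2(5H)-one | O=C1C=C(Br)CO1 | starting material
18 | 4-[(1E,3E)-4-(hydroxymethyl)-6-[(4aR,8aS)-2,5,5,8a-tetramethyl-3,4,4a,5,6,7,8,8a-octahydronaphthalen-1-yl]hexa-1,3-dien-1-yl]furan-2(5H)-one | CC1=C(CC/C(=C\C=C\C2=CC(=O)OC2)CO)[C@@]2(C)CCCC(C)(C)[C@H]2CC1 | target

**Step count**

Total: 7 steps. Longest linear sequence: 7 steps (1 + 2 → 4 → 5 → 7 → 10 → 15 → 16 → 18).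

**Three steps most likely to fail**

Step 1 (the proposed new step). The racemic radical addition to free 1 may compete with the iminium pathway, the iminium of an α-substituted enone forms slowly, and the amine may be alkylated by 2. Fallback with known chemistry, setting out from 2 and coming back at 4: 2 is used to C-alkylate 2-methylcyclopentane-1,3-dione F1 (t-BuOK, NaI, DMSO), which gives the prochiral 2-methyl-2-(4-methylpent-3-en-1-yl)cyclopentane-1,3-dione F2. Asymmetric transfer hydrogenation with RuCl(p-cymene)[(R,R)-TsDPEN] or its mirror image (whichever reduces the required carbonyl), HCO2H/Et3N, differentiates the two enantiotopic carbonyl groups and fixes the quaternary centre in (2R,3R)-3-hydroxy-2-methyl-2-(4-methylpent-3-en-1-yl)cyclopentan-1-one F3. TsNHNH2 in MeOH gives N'-[(2S,3R)-3-hydroxy-2-methyl-2-(4-methylpent-3-en-1-yl)cyclopentylidene]-4-methylbenzenesulfonohydrazide F4. Fe(acac)3/PhSiH3 in EtOH (hydrogen-atom transfer to the alkene, 6-exo attack of the tertiary radical on the hydrazone carbon), then Et3N/MeOH at 65 °C to expel sulfinate and N2, closes ring A and leaves the ring-fusion hydrogen, giving the cis-fused (1R,3aR,7aS)-4,4,7a-trimethyloctahydro-1H-inden-1-ol F5. Dess–Martin periodinane oxidises it to 4.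

Step 4. The triflate is tetrasubstituted and sits next to a quaternary carbon, so oxidative addition and transmetalation of the sp3 partner may be slow and lose out to protodeboronation or β-hydride elimination. Fallback, setting out from 7 and coming back at 10: Stille coupling of 7 with Bu3SnCH=CH2 (Pd(PPh3)4, LiCl, THF, 65 °C), an sp2–sp2 coupling that tolerates the hindrance, gives (4aR,8aS)-1-ethenyl-2,5,5,8a-tetramethyl-3,4,4a,5,6,7,8,8a-octahydronaphthalene F6. 9-BBN adds only to its vinyl group and gives 9-{2-[(4aR,8aS)-2,5,5,8a-tetramethyl-3,4,4a,5,6,7,8,8a-octahydronaphthalen-1-yl]ethyl}-9-borabicyclo[3.3.1]nonane F7. Treatment with ethyl bromoacetate and t-BuOK (Brown α-alkylation, 1,2-shift of the primary alkyl group from boron to carbon) gives ester 10.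

Step 7. The allyl-palladium intermediate formed from the diene can be diverted (elimination toward the CH2OH carbon, isomerisation), and the butenolide is base-sensitive. Fallback, setting out from 16 and coming back at 18: cross-metathesis of the terminal alkene of 16 with vinylboronic acid pinacol ester (second-generation Grubbs catalyst, CH2Cl2, 40 °C) gives (2E,4E)-2-{2-[(4aR,8aS)-2,5,5,8a-tetramethyl-3,4,4a,5,6,7,8,8a-octahydronaphthalen-1-yl]ethyl}-5-(4,4,5,5-tetramethyl-1,3,2-dioxaborolan-2-yl)penta-2,4-dien-1-ol F8. Suzuki–Miyaura coupling of it with 17 (PdCl2(dppf), K3PO4 (aq), THF, 50 °C) gives 18.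

Further compounds
F1 | step 1 | 2-methylcyclopentane-1,3-dione (bought) | CC1C(=O)CCC1=O
F2 | step 1 | 2-methyl-2-(4-methylpent-3-en-1-yl)cyclopentane-1,3-dione | CC(C)=CCCC1(C)C(=O)CCC1=O
F3 | step 1 | (2R,3R)-3-hydroxy-2-methyl-2-(4-methylpent-3-en-1-yl)cyclopentan-1-one | O=C1CC[C@@H](O)[C@@]1(C)CCC=C(C)C
F4 | step 1 | N'-[(2S,3R)-3-hydroxy-2-methyl-2-(4-methylpent-3-en-1-yl)cyclopentylidene]-4-methylbenzenesulfonohydrazide | Cc1ccc(cc1)S(=O)(=O)NN=C1CC[C@@H](O)[C@@]1(C)CCC=C(C)C
F5 | step 1 | (1R,3aR,7aS)-4,4,7a-trimethyloctahydro-1H-inden-1-ol | O[C@@H]1CC[C@@H]2C(C)(C)CCC[C@]12C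
F6 | step 4 | (4aR,8aS)-1-ethenyl-2,5,5,8a-tetramethyl-3,4,4a,5,6,7,8,8a-octahydronaphthalene | CC1=C(C=C)[C@@]2(C)CCCC(C)(C)[C@H]2CC1
F7 | step 4 | 9-{2-[(4aR,8aS)-2,5,5,8a-tetramethyl-3,4,4a,5,6,7,8,8a-octahydronaphthalen-1-yl]ethyl}-9-borabicyclo[3.3.1]nonane | CC1=C(CCB3C4CCCC3CCC4)[C@@]2(C)CCCC(C)(C)[C@H]2CC1
F8 | step 7 | (2E,4E)-2-{2-[(4aR,8aS)-2,5,5,8a-tetramethyl-3,4,4a,5,6,7,8,8a-octahydronaphthalen-1-yl]ethyl}-5-(4,4,5,5-tetramethyl-1,3,2-dioxaborolan-2-yl)penta-2,4-dien-1-ol | CC1=C(CC/C(=C\C=C\B3OC(C)(C)C(C)(C)O3)CO)[C@@]2(C)CCCC(C)(C)[C@H]2CC1
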